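**Retrosynthetic overview**
1. Target 21 ⇐ double epoxidation of the (E,E)-1(10),4-diene 19 from the ring periphery; the tiglate is already in place (oxiranes are the last rings formed).
2. The 10-membered carbocycle and the butenolide are closed together: Ni/Cr coupling across C6–C7 between a (Z)-β-triflyloxy enoate and an enal, then lactonisation (16 → 18).
3. Enol triflate 16 ⇐ β-keto ester 15 ⇐ Roskamp coupling of α-tigloyloxy aldehyde 11 with diazoester 14 (adds C11, C12, C13).
4. C8, the first stereocentre, and its tiglate ⇐ amine-catalysed asymmetric α-tigloyloxylation of achiral dialdehyde 7 with ditigloyl peroxide 10 (key step, new).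
5. Dialdehyde 7 ⇐ (2E,6E)-farnesyl acetate by cleavage of the terminal alkene.

Assumption: ring positions use germacrane numbering (C1–C15); the racemic epoxide of step 1 is only a cleavage handle and its stereocentre is excised in step 2.

**Route**

Step 1
Reactants: 1 (2E,6E)-farnesyl acetate
Product: 4 (2E,6E)-10,11-epoxy-10,11-dihydrofarnesol (racemic), via bromohydrin 2 (not isolated), via epoxy acetate 3 (not isolated)
Conditions: NBS, THF/H2O, 0 °C; then K2CO3, MeOH, rt
Reagents that add atoms: water O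
Why: Terminal-selective bromohydrin formation (van Tamelen) on the most electron-rich, least hindered alkene, then base closure to the epoxide and methanolysis of the acetate.

Step 2
Reactants: 4 (2E,6E)-10,11-epoxy-10,11-dihydrofarnesol
Product: 6 (4E,8E)-10-hydroxy-4,8-dimethyldeca-4,8-dienal, via triol 5 (not isolated)
Conditions: H5IO6, THF/H2O, 0 °C
Reagents that add atoms: none
Why: Periodic acid hydrolyses the epoxide and cleaves the glycol (Malaprade cleavage), releasing acetone and leaving both E-alkenes and the allylic alcohol intact.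

Step 3
Reactants: 6 (4E,8E)-10-hydroxy-4,8-dimethyldeca-4,8-dienal
Product: 7 (2E,6E)-3,7-dimethyldeca-2,6-dienedial
Conditions: MnO2, CH2Cl2, rt
Reagents that add atoms: none
Why: MnO2 oxidises only the allylic alcohol (allylic oxidation) to the (E)-enal, giving the achiral dialdehyde whose two aldehydes differ strongly in reactivity.

Step 4
Reactants: 8 tiglic acid (2 equiv)
Product: 10 ditigloyl peroxide, via peroxytiglic acid 9 (not isolated)
Conditions: H2O2 (50% aq., 0.5 equiv), DCC, CH2Cl2, −15 to 0 °C; used as a titrated solution, never concentrated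
Reagents that add atoms: hydrogen peroxide OO
Why: Carbodiimide-mediated condensation of a carboxylic acid with H2O2 is the standard preparation of symmetrical diacyl peroxides.

Step 5
Reactants: 7 (2E,6E)-3,7-dimethyldeca-2,6-dienedial; 10 ditigloyl peroxide
Product: 11 (2S,4E,8E)-4,8-dimethyl-1,10-dioxodeca-4,8-dien-2-yl (E)-2-methylbut-2-enoate
Conditions: (S)-2-tritylpyrrolidine (10 mol%), hydroquinone (10 mol%), THF, 0 °C
Reagents that add atoms: none
Why: Proposed new method: enamine-mediated asymmetric α-acyloxylation with an alkenoyl peroxide — the catalyst condenses only with the enolisable saturated aldehyde of 7, and the (E)-enamine attacks a peroxide oxygen of 10 in an SN2-type step on the O–O bond (tiglate leaves) from the face not covered by the trityl group, which forms the C8–O bond, sets C8 as S and installs the tiglate of the target in one operation; the closest known reaction type is the secondary-amine-catalysed α-benzoyloxylation of aldehydes with dibenzoyl peroxide, and the tigloyl alkene is trisubstituted and electron-poor, so conjugate addition should not compete.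

Step 6
Reactants: 12 ethyl diazoacetate
Product: 14 ethyl 3-[(tert-butyldimethylsilyl)oxy]-2-diazopropanoate, via hydroxy diazoester 13 (not isolated)
Conditions: (CH2O)n, DBU (10 mol%), MeCN, rt; then imidazole, TBSCl, 0 °C to rt
Reagents that add atoms: formaldehyde (as paraformaldehyde) C=O; tert-butyldimethylsilyl chloride CC(C)(C)[Si](C)(C)Cl
Why: DBU-catalysed aldol-type addition of the diazo carbon to formaldehyde, then silylation in the same flask, gives the C11–C12–C13 unit with the primary alcohol masked.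

Step 7
Reactants: 11 α-tigloyloxy dialdehyde; 14 ethyl 3-[(tert-butyldimethylsilyl)oxy]-2-diazopropanoate
Product: 15 ethyl (4S,6E,10E)-2-{[(tert-butyldimethylsilyl)oxy]methyl}-6,10-dimethyl-4-[(E)-2-methylbut-2-enoyloxy]-3,12-dioxododeca-6,10-dienoate (C2 epimers and enol)
Conditions: Sc(OTf)3 (5 mol%), CH2Cl2, −40 °C
Reagents that add atoms: none
Why: Roskamp homologation — the diazo carbon adds to the Lewis-acid-activated α-acyloxy aldehyde (much more electrophilic than the β,β-disubstituted enal) and 1,2-hydride shift with loss of N2 gives the β-keto ester; C8 is untouched because enolisation goes toward C11, and the C11 centre is irrelevant since it becomes sp2 in step 8.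

Step 8
Reactants: 15 β-keto ester
Product: 16 ethyl (2Z,4S,6E,10E)-2-{[(tert-butyldimethylsilyl)oxy]methyl}-6,10-dimethyl-4-[(E)-2-methylbut-2-enoyloxy]-12-oxo-3-[(trifluoromethanesulfonyl)oxy]dodeca-2,6,10-trienoate
Conditions: NaH (1.05 equiv), THF, 0 °C; then Tf2O, −78 to −20 °C
Reagents that add atoms: triflic anhydride O=S(=O)(OS(=O)(=O)C(F)(F)F)C(F)(F)F
Why: The sodium enolate of the β-keto ester is a chelate with enolate oxygen and ester carbonyl cis, so O-triflation gives the (Z)-enol triflate (OTf cis to CO2Et), the geometry needed for lactonisation; only the doubly activated C11–H is removed.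

Step 9
Reactants: 16 (Z)-enol triflate enal
Product: 18 (6R,8S)-13-[(tert-butyldimethylsilyl)oxy]-8-(tigloyloxy)germacra-1(10)E,4E,7(11)-trien-12,6-olide, via seco hydroxy ester 17 (not isolated)
Conditions: CrCl2 (8 equiv), NiCl2 (2 mol%), DMF/THF, 2 mM (slow addition), rt; then aq. sodium serinate work-up; PPTS, CH2Cl2
Reagents that add atoms: none
Why: Nozaki–Hiyama–Kishi reaction — Ni(0) inserts into the vinyl triflate, the vinylchromium(III) adds 1,2 to the enal under high dilution and the alkoxide closes onto the cis ester; C6 is set by C8, whose hydrogen eclipses the enoate C=C (A1,3 strain against CH2OTBS) so the tether delivers the aldehyde on the C9 face with its chain turned away from the ester, giving the 6,8-cis-dioxygenated lactone (6R here, 6S in the target numbering after epoxidation).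

Step 10
Reactants: 18 silyl-protected macrolactone
Product: 19 (6R,8S)-13-hydroxy-8-(tigloyloxy)germacra-1(10)E,4E,7(11)-trien-12,6-olide
Conditions: HF·pyridine, pyridine, THF, 0 °C
Reagents that add atoms: none
Why: Buffered fluoride cleaves the primary TBS ether without acid-induced transannular cyclisation of the 1,5-diene and without touching the tiglate or lactone.

Step 11
Reactants: 19 13-hydroxy triene lactone
Product: 21 (1R,4R,5R,6S,8S,10R)-1,10:4,5-diepoxy-13-hydroxy-8-(tigloyloxy)germacr-7(11)-en-12,6-olide (target), via 1(10)-monoepoxide 20 (not isolated)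
Conditions: dimethyldioxirane (2.5 equiv), acetone, −20 to 0 °C
Reagents that add atoms: dimethyldioxirane CC1(C)OO1
Why: Electrophilic dioxirane epoxidation reacts only with the two electron-rich trisubstituted ring alkenes (butenolide and tiglate alkenes are electron-poor) and, as in peracid epoxidations of germacranolides, attacks each E-alkene from the ring periphery of the crown conformer (C14 and C15 syn, H6 eclipsing the 4,5-alkene), giving the trans (1R,10R) and (4R,5R) oxiranes.

**Compound list**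
1 | (2E,6E)-farnesyl acetate | CC(C)=CCC/C(C)=C/CC/C(C)=C/COC(C)=O | starting material
2 | (2E,6E)-10-bromo-11-hydroxy-10,11-dihydrofarnesyl acetate (racemic) | CC(C)(O)C(Br)CC/C(C)=C/CC/C(C)=C/COC(C)=O | intermediate
3 | (2E,6E)-10,11-epoxy-10,11-dihydrofarnesyl acetate (racemic) | CC1(C)OC1CC/C(C)=C/CC/C(C)=C/COC(C)=O | intermediate
4 | (2E,6E)-10,11-epoxy-10,11-dihydrofarnesol (racemic) | CC1(C)OC1CC/C(C)=C/CC/C(C)=C/CO | intermediate
5 | (2E,6E)-3,7,11-trimethyldodeca-2,6-diene-1,10,11-triol (racemic) | CC(C)(O)C(O)CC/C(C)=C/CC/C(C)=C/CO | intermediate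
6 | (4E,8E)-10-hydroxy-4,8-dimethyldeca-4,8-dienal | O=CCC/C(C)=C/CC/C(C)=C/CO | intermediate
7 | (2E,6E)-3,7-dimethyldeca-2,6-dienedial | O=CCC/C(C)=C/CC/C(C)=C/C=O | intermediate
8 | tiglic acid, (E)-2-methylbut-2-enoic acid | C/C=C(\C)C(=O)O | starting material
9 | peroxytiglic acid | C/C=C(\C)C(=O)OO | intermediate
10 | ditigloyl peroxide, bis[(E)-2-methylbut-2-enoyl] peroxide | C/C=C(\C)C(=O)OOC(=O)/C(C)=C/C | intermediate
11 | (2S,4E,8E)-4,8-dimethyl-1,10-dioxodeca-4,8-dien-2-yl (E)-2-methylbut-2-enoate | C/C=C(\C)C(=O)O[C@H](C=O)C/C(C)=C/CC/C(C)=C/C=O | intermediate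
12 | ethyl diazoacetate | CCOC(=O)C=[N+]=[N-] | starting material
13 | ethyl 2-diazo-3-hydroxypropanoate | CCOC(=O)C(CO)=[N+]=[N-] | intermediate
14 | ethyl 3-[(tert-butyldimethylsilyl)oxy]-2-diazopropanoate | CCOC(=O)C(CO[Si](C)(C)C(C)(C)C)=[N+]=[N-] | intermediate
15 | ethyl (4S,6E,10E)-2-{[(tert-butyldimethylsilyl)oxy]methyl}-6,10-dimethyl-4-(tigloyloxy)-3,12-dioxododeca-6,10-dienoate (C2 epimers) | C/C=C(\C)C(=O)O[C@H](C(=O)C(CO[Si](C)(C)C(C)(C)C)C(=O)OCC)C/C(C)=C/CC/C(C)=C/C=O | intermediate
16 | ethyl (2Z,4S,6E,10E)-2-{[(tert-butyldimethylsilyl)oxy]methyl}-6,10-dimethyl-4-(tigloyloxy)-12-oxo-3-(triflyloxy)dodeca-2,6,10-trienoate | C/C=C(\C)C(=O)O[C@H](/C(OS(=O)(=O)C(F)(F)F)=C(\CO[Si](C)(C)C(C)(C)C)C(=O)OCC)C/C(C)=C/CC/C(C)=C/C=O | intermediate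
17 | ethyl 3-[(tert-butyldimethylsilyl)oxy]-2-[(6R,8S)-6-hydroxy-8-(tigloyloxy)germacra-1(10)E,4E-dien-7-ylidene]propanoate (ester cis to C6) | C/C=C(\C)C(=O)O[C@H]1C/C(C)=C/CC/C(C)=C/[C@@H](O)/C1=C(/CO[Si](C)(C)C(C)(C)C)C(=O)OCC | intermediate
18 | (6R,8S)-13-[(tert-butyldimethylsilyl)oxy]-8-(tigloyloxy)germacra-1(10)E,4E,7(11)-trien-12,6-olide | C/C=C(\C)C(=O)O[C@H]1C/C(C)=C/CC/C(C)=C/[C@H]2OC(=O)C(CO[Si](C)(C)C(C)(C)C)=C12 | intermediate
19 | (6R,8S)-13-hydroxy-8-(tigloyloxy)germacra-1(10)E,4E,7(11)-trien-12,6-olide | C/C=C(\C)C(=O)O[C@H]1C/C(C)=C/CC/C(C)=C/[C@H]2OC(=O)C(CO)=C12 | intermediate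
20 | (1R,6R,8S,10R)-1,10-epoxy-13-hydroxy-8-(tigloyloxy)germacra-4E,7(11)-dien-12,6-olide | C/C=C(\C)C(=O)O[C@H]1C[C@@]2(C)O[C@@H]2CC/C(C)=C/[C@H]2OC(=O)C(CO)=C12 | intermediate
21 | (1R,4R,5R,6S,8S,10R)-1,10:4,5-diepoxy-13-hydroxy-8-(tigloyloxy)germacr-7(11)-en-12,6-olide | C/C=C(\C)C(=O)O[C@H]1C[C@@]2(C)O[C@@H]2CC[C@@]2(C)O[C@@H]2[C@H]2OC(=O)C(CO)=C12 | target

**Step count:** 11 steps in total. Longest linear sequence: 9 steps (steps 1, 2, 3, 5, 7, 8, 9, 10, 11).

**Three steps most likely to fail**

Step 5 (the new α-tigloyloxylation). The alkenoyl peroxide is less electrophilic than dibenzoyl peroxide, it may acylate the catalyst nitrogen, and the enal end of 7 could enter dienamine chemistry. If the sense of induction is opposite to the benzoyloxylation precedent, the (R)-catalyst is used instead. The fallback uses only known chemistry and sets out from 7. Dibenzoyl peroxide with the same catalyst (the known benzoyloxylation) gives (2S,4E,8E)-4,8-dimethyl-1,10-dioxodeca-4,8-dien-2-yl benzoate F1. Under the conditions of steps 7, 8 and 9 this is taken to the benzoate β-keto ester F2, the benzoate (Z)-enol triflate F3 and the macrolactone 8-benzoate F4. K2CO3 in MeOH at 0 °C removes the benzoate to give the 8-hydroxy macrolactone F5. Yamaguchi esterification of F5 with tiglic acid 8 (2,4,6-trichlorobenzoyl chloride, Et3N, DMAP) comes back to the route at 18.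

Step 7 (Roskamp coupling). A silyloxymethyl diazoester is a weaker nucleophile than ethyl diazoacetate, alkyl rather than hydride shift or β-elimination of the silyloxy group could intervene, and the enal may compete. The fallback sets out from 11. The lithium enolate of commercial ethyl 3-[(tert-butyldimethylsilyl)oxy]propanoate (LDA, THF, −78 °C, quenched cold with AcOH to stop tiglate migration) adds to the saturated aldehyde to give the β-hydroxy ester F6 as a diastereomer mixture. Dess–Martin periodinane with NaHCO3 oxidises F6 and comes back to the route at 15.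

Step 9 (Ni/Cr macrocyclisation). The tetrasubstituted triflate may insert slowly, the conjugated enal is a weak electrophile, oligomers or an allene from loss of the C8 ester may form, and the C6 selectivity rests on a conformational model. The fallback sets out from 16 and installs the 4,5-oxirane first, so the ring closes on a non-conjugated, more electrophilic aldehyde, as in known germacranolide closures. Organocatalytic epoxidation of the enal ((S)-diarylprolinol silyl ether, H2O2, CH2Cl2) gives the 4α,5β-epoxy aldehyde F7. The same Ni/Cr conditions, with chromium chelated between aldehyde and oxirane oxygens directing C6, give the 4,5-epoxy macrolactone F8. HF·pyridine gives the 13-hydroxy 4,5-epoxide F9. Dimethyldioxirane (1.2 equiv) then epoxidises the remaining 1(10)-alkene and comes back to the route at 21.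

**Further compounds**
F1 | step 5 | (2S,4E,8E)-4,8-dimethyl-1,10-dioxodeca-4,8-dien-2-yl benzoate | O=C(O[C@H](C=O)C/C(C)=C/CC/C(C)=C/C=O)c1ccccc1
F2 | step 5 | ethyl (4S,6E,10E)-4-(benzoyloxy)-2-{[(tert-butyldimethylsilyl)oxy]methyl}-6,10-dimethyl-3,12-dioxododeca-6,10-dienoate | O=C(O[C@H](C(=O)C(CO[Si](C)(C)C(C)(C)C)C(=O)OCC)C/C(C)=C/CC/C(C)=C/C=O)c1ccccc1
F3 | step 5 | ethyl (2Z,4S,6E,10E)-4-(benzoyloxy)-2-{[(tert-butyldimethylsilyl)oxy]methyl}-6,10-dimethyl-12-oxo-3-(triflyloxy)dodeca-2,6,10-trienoate | O=C(O[C@H](/C(OS(=O)(=O)C(F)(F)F)=C(\CO[Si](C)(C)C(C)(C)C)C(=O)OCC)C/C(C)=C/CC/C(C)=C/C=O)c1ccccc1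
F4 | step 5 | (6R,8S)-8-(benzoyloxy)-13-[(tert-butyldimethylsilyl)oxy]germacra-1(10)E,4E,7(11)-trien-12,6-olide | O=C(O[C@H]1C/C(C)=C/CC/C(C)=C/[C@H]2OC(=O)C(CO[Si](C)(C)C(C)(C)C)=C12)c1ccccc1
F5 | step 5 | (6R,8S)-13-[(tert-butyldimethylsilyl)oxy]-8-hydroxygermacra-1(10)E,4E,7(11)-trien-12,6-olide | O[C@H]1C/C(C)=C/CC/C(C)=C/[C@H]2OC(=O)C(CO[Si](C)(C)C(C)(C)C)=C12
F6 | step 7 | ethyl (4S,6E,10E)-2-{[(tert-butyldimethylsilyl)oxy]methyl}-3-hydroxy-6,10-dimethyl-12-oxo-4-(tigloyloxy)dodeca-6,10-dienoate (C2/C3 diastereomers) | C/C=C(\C)C(=O)O[C@H](C(O)C(CO[Si](C)(C)C(C)(C)C)C(=O)OCC)C/C(C)=C/CC/C(C)=C/C=O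
F7 | step 9 | 4α,5β-epoxy aldehyde of 16 (10,11-epoxide of the dodecatrienoate chain) | C/C=C(\C)C(=O)O[C@H](/C(OS(=O)(=O)C(F)(F)F)=C(\CO[Si](C)(C)C(C)(C)C)C(=O)OCC)C/C(C)=C/CC[C@@]1(C)O[C@@H]1C=O
F8 | step 9 | (4R,5R,6S,8S)-13-[(tert-butyldimethylsilyl)oxy]-4,5-epoxy-8-(tigloyloxy)germacra-1(10)E,7(11)-dien-12,6-olide | C/C=C(\C)C(=O)O[C@H]1C/C(C)=C/CC[C@@]2(C)O[C@@H]2[C@H]2OC(=O)C(CO[Si](C)(C)C(C)(C)C)=C12
F9 | step 9 | (4R,5R,6S,8S)-4,5-epoxy-13-hydroxy-8-(tigloyloxy)germacra-1(10)E,7(11)-dien-12,6-olide | C/C=C(\C)C(=O)O[C@H]1C/C(C)=C/CC[C@@]2(C)O[C@@H]2[C@H]2OC(=O)C(CO)=C12
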